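Readings and results stem from a simulated flask with constants of no real substance, and the scatter is random.

Time was what the green run had to tell me about the flask, which was to stand for 2.5 d at a lower concentration.

- green: E 1.2 M; D 1.2 M; L 1 equiv; Q 2 mol%; run made earlier
- flask: E 0.80 M; L 1.00 equiv; Q 2 mol%; D 0.80 M; time 2.5 d

green run (percent of the E and D together charged)

| time / h | X / % | G / % | E / % |
|---|---|---|---|
| 1.50 | 0 | 0.3 | 49.8 |
| 5.00 | 0 | 0 | 49.6 |
| 8.00 | 0.3 | 0 | 49.6 |
| 12.0 | 1.4 | 0.4 | 48.9 |
| 20.0 | 2.6 | 0 | 48.4 |

(scatter of a reading: 0.3 percentage points)

- J is single-handed; E and D are mirror images of each other, charged as a racemate, each of them at the stated concentration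
- steps thought possible: L + J + E -> J + X; L + J + D -> J + G; E <-> D; Q -> J; J -> Z
- an excess is below zero if the other one leads
- no earlier run changes the charge of Q; that part of a forecast is a guess

* excess of X over G in the product at 6.0 h
* excess of X over G in the product at 2.5 d
* part of the E and D charged together that has reacted at 2.5 d

In the first instants of the green run nothing showed: X read 0 % at 5.00 h, yet 2.6 % at 20.0 h. I read this as Q slowly becoming J, so that c(J) climbs with time and X with its square. That gave 124 h for the green run. The flask has c(L) and c(J) both lower by the ratio of the charges, so I stretched this to 186 h, the lag clock of the flask: the time such that X, as a share of the charge, is the square of time over this clock.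

At 6.0 h the clock said 0.104 %, below the scatter of 0.3 percentage points, so no excess could be read there. At 30.0 h it said 2.60 %, with J still climbing and L barely touched. At the end it said 10.4 %, and there the charge begins to matter. L was charged equal to E, so this much X takes 20.8 % of L. I put that back in: the rate stands lower by three times the first answer at the end, and by about half of that over a run weighted to its late hours, which gave me 8.78 %. The green run was too short to show whether J kept climbing.

The forecast gave 91 % (72 % to 100 %), 89 % (70 % to 98 %) and 7 % (3.5 % to 11.5 %), noting that “G never rises above noise, so the selectivity is high”. Its 7 % stood below my 8.78 %; for the excesses I had no figure of my own.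

The flask gave 96.7 %, 96.7 % and 7.61 %.

    L + J + E → J + X (k = 0.720 M⁻² h⁻¹)
    L + J + D → J + G (k = 0.0120 M⁻² h⁻¹)
    E ⇌ D (k = 0.140 h⁻¹)
    Q → J (k = 0.0150 h⁻¹)
    J → Z (k = 0.00490 h⁻¹)

The lag clock said 2.60 % at 1.25 d, when the flask had 2.50 % reacted. At the end, with the charge put back, I had said 8.78 % against 7.61 %, and J had gone from 33.5 % to 50.3 %, below the 67.0 % of a steady climb. The late waking of Q and the short time held the flask there: with the catalyst active from the start it reached 17.6 %, and in ten times the time 36.9 %. The clock goes with the inverse root of the Q charged, so the flask with 0.5 mol% of Q had 372 h, which said 2.60 %, and that flask reached 2.09 %.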